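**Plan**

- The target is cut first at its three phenolic O–H bonds (two are carried as benzyl ethers) and at the diarylmethane CH2, which is traced back to an aryl ketone.
- The central ring is a resorcinol monomethyl ether: the free OH sits on C1, next to C2 (which carries the 4-hydroxybenzyl group); the phenethyl chain is on C3 and OMe on C5. Ring atoms C1–C6–C5–C4 therefore map onto a 1,1,3-trioxygenated butadiene, and C2–C3 onto an alkyne carrying an aroyl group on C2.
- The two ring bonds C1–C2 and C4–C3 are cut as a [4+2] cycloaddition; the ynone is cut further at C(=O)–C(sp) and at the ArCH2–CH2 bond of the phenethyl chain.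
- Forward: propargylation of the benzylic bromide, protodesilylation and acyl Sonogashira coupling give the ynone; the diene is made in one step; the central ring arises last by cycloaddition–aromatization; ketone reduction and hydrogenolysis finish.
- Stereochemistry: none has to be set.

Key step: step 5

Remark: the target has no stereocentre and no stereogenic double bond, so it is achiral and the requirement of a single enantiomer is met without enantiocontrol. The only stereocentres on the way (in 11 and 14) are formed as racemates and are erased.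
Remark: the C1 geometry of diene 10 is drawn as (1Z); it is of no consequence because that carbon becomes an arene carbon.

**Route**

Step 1
Reactants: 1 3-(benzyloxy)benzyl bromide; 2 1-(trimethylsilyl)propyne
Product: 4 [4-[3-(benzyloxy)phenyl]but-1-yn-1-yl]trimethylsilane, via lithiated silylpropyne 3 (not isolated)
Conditions: 2, n-BuLi, THF, −78 °C; then 1, −78 °C → rt
Reagents that add atoms: none
Why: Propargylic lithiation of 1-(trimethylsilyl)propyne and SN2 alkylation with a reactive benzylic bromide is a standard three-carbon homologation, the silyl group steering attack to the propargylic terminus so that the alkyne and not the allene should form.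

Step 2
Reactants: 4 [4-[3-(benzyloxy)phenyl]but-1-yn-1-yl]trimethylsilane
Product: 5 1-(benzyloxy)-3-(but-3-yn-1-yl)benzene
Conditions: K2CO3 (cat.), MeOH, rt
Reagents that add atoms: none
Why: Carbonate-catalysed methanolysis of the C(sp)–Si bond (protodesilylation of an alkynylsilane) is routine and should leave the benzyl ether untouched.

Step 3
Reactants: 5 1-(benzyloxy)-3-(but-3-yn-1-yl)benzene; 6 4-(benzyloxy)benzoyl chloride
Product: 7 1-[4-(benzyloxy)phenyl]-5-[3-(benzyloxy)phenyl]pent-2-yn-1-one
Conditions: PdCl2(PPh3)2 (2 mol%), CuI (4 mol%), Et3N (1.1 equiv), THF, rt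
Reagents that add atoms: none
Why: Acyl Sonogashira coupling of an aroyl chloride with a terminal alkyne gives aryl ynones directly at room temperature, and with only about one equivalent of amine the propargylic CH2 should not isomerise.

Step 4
Reactants: 8 methyl (E)-3-methoxybut-2-enoate
Product: 10 (1Z)-1,3-dimethoxy-1-(trimethylsilyloxy)buta-1,3-diene, via lithium dienolate 9 (not isolated)
Conditions: LDA, THF, −78 °C; then TMSCl, −78 °C → rt; distillation
Reagents that add atoms: chlorotrimethylsilane, C[Si](C)(C)Cl
Why: γ-Deprotonation of the vinylogous carbonate by LDA and O-silylation of the dienolate is the established preparation of this silyl ketene acetal diene.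

Step 5
Reactants: 7 1-[4-(benzyloxy)phenyl]-5-[3-(benzyloxy)phenyl]pent-2-yn-1-one; 10 (1Z)-1,3-dimethoxy-1-(trimethylsilyloxy)buta-1,3-diene
Product: 13 [4-(benzyloxy)phenyl][2-[2-[3-(benzyloxy)phenyl]ethyl]-6-hydroxy-4-methoxyphenyl]methanone, via silyl ketal cycloadduct 11 (not isolated), via aryl trimethylsilyl ether 12 (not isolated)
Conditions: 10 (2.5 equiv), PhMe, 90 °C, sealed tube; then 1 M HCl, THF, rt
Reagents that add atoms: none
Why: A thermal, asynchronous normal-demand Diels–Alder reaction joins the diene CH2 terminus to the alkyne carbon bearing the phenethyl chain and the ketene-acetal carbon to the aroyl-bearing alkyne carbon; the cyclohexa-1,4-diene 11 then loses methanol from its mixed ketal carbon to give aryl silyl ether 12, which dilute acid hydrolyses to phenol 13. The closest known reaction type is the cycloaddition–aromatization of 1,1,3-trioxygenated butadienes with acetylenic carbonyl compounds and quinones to give resorcinol monoethers. The central six-membered carbocycle is closed by the intermolecular [4+2] cycloaddition itself, both ring bonds forming in that one event. No stereocentre remains in 13, the ketal carbon of 11 being racemic and destroyed on aromatization. The regiochemistry needed is secured by matched polarization, the largest HOMO coefficient lying at the diene CH2 terminus and the largest LUMO coefficient at the ynone β-carbon, so the aroyl group ends up next to the ketal-derived oxygen. The oxygen differentiation needed is secured by expulsion of methanol with retention of the silyloxy group, so that the oxygen ortho to the ketone emerges as the free phenol and the remote one as the methyl ether.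

Step 6
Reactants: 13 [4-(benzyloxy)phenyl][2-[2-[3-(benzyloxy)phenyl]ethyl]-6-hydroxy-4-methoxyphenyl]methanone
Product: 14 2-[[4-(benzyloxy)phenyl](hydroxy)methyl]-3-[2-[3-(benzyloxy)phenyl]ethyl]-5-methoxyphenol (racemic)
Conditions: NaBH4 (excess), THF–MeOH, 0 °C → rt; aq. NH4Cl; used crude
Reagents that add atoms: none
Why: Borohydride reduction of o-hydroxybenzophenones to o-hydroxybenzhydrols is standard, the ortho,ortho'-disubstitution twisting the carbonyl out of conjugation with the resorcinol ring so that hydride addition should remain feasible; the carbinol centre forms without control as the racemate, which is immaterial because step 7 removes it.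

Step 7
Reactants: 14 2-[[4-(benzyloxy)phenyl](hydroxy)methyl]-3-[2-[3-(benzyloxy)phenyl]ethyl]-5-methoxyphenol
Product: 15 2-(4-hydroxybenzyl)-3-[2-(3-hydroxyphenyl)ethyl]-5-methoxyphenol (IN1159)
Conditions: H2 (1 atm), 10% Pd/C, EtOAc–AcOH, rt
Reagents that add atoms: none
Why: Palladium-catalysed benzylic hydrogenolysis should cleave both aryl benzyl ethers and the doubly benzylic, electron-rich carbinol C–O bond (assisted by acetic acid) in one operation, while the aryl methyl ether and the arenes are inert at 1 atm.

**Compound list**

1 | 3-(benzyloxy)benzyl bromide | BrCc1cccc(OCc2ccccc2)c1 | starting material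
2 | 1-(trimethylsilyl)propyne | CC#C[Si](C)(C)C | starting material
3 | [3-(trimethylsilyl)prop-2-yn-1-yl]lithium (formed in the flask, not isolated) | [Li]CC#C[Si](C)(C)C | intermediate
4 | [4-[3-(benzyloxy)phenyl]but-1-yn-1-yl]trimethylsilane | C[Si](C)(C)C#CCCc1cccc(OCc2ccccc2)c1 | intermediate
5 | 1-(benzyloxy)-3-(but-3-yn-1-yl)benzene | C#CCCc1cccc(OCc2ccccc2)c1 | intermediate
6 | 4-(benzyloxy)benzoyl chloride | O=C(Cl)c1ccc(OCc2ccccc2)cc1 | starting material
7 | 1-[4-(benzyloxy)phenyl]-5-[3-(benzyloxy)phenyl]pent-2-yn-1-one | O=C(C#CCCc1cccc(OCc2ccccc2)c1)c1ccc(OCc2ccccc2)cc1 | intermediate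
8 | methyl (E)-3-methoxybut-2-enoate | CO/C(C)=C/C(=O)OC | starting material
9 | lithium (1E)-1,3-dimethoxybuta-1,3-dien-1-olate, O–Li cis to C3 (formed in the flask, not isolated) | C=C(OC)/C=C(/OC)O[Li] | intermediate
10 | (1Z)-1,3-dimethoxy-1-(trimethylsilyloxy)buta-1,3-diene | C=C(OC)/C=C(/OC)O[Si](C)(C)C | intermediate
11 | [4-(benzyloxy)phenyl][2-[2-[3-(benzyloxy)phenyl]ethyl]-4,6-dimethoxy-6-(trimethylsilyloxy)cyclohexa-1,4-dien-1-yl]methanone, racemic (not isolated) | COC1=CC(OC)(O[Si](C)(C)C)C(=C(C1)CCc1cccc(OCc2ccccc2)c1)C(=O)c1ccc(OCc2ccccc2)cc1 | intermediate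
12 | [4-(benzyloxy)phenyl][2-[2-[3-(benzyloxy)phenyl]ethyl]-4-methoxy-6-(trimethylsilyloxy)phenyl]methanone (not isolated) | COc1cc(O[Si](C)(C)C)c(C(=O)c2ccc(OCc3ccccc3)cc2)c(CCc2cccc(OCc3ccccc3)c2)c1 | intermediate
13 | [4-(benzyloxy)phenyl][2-[2-[3-(benzyloxy)phenyl]ethyl]-6-hydroxy-4-methoxyphenyl]methanone | COc1cc(O)c(C(=O)c2ccc(OCc3ccccc3)cc2)c(CCc2cccc(OCc3ccccc3)c2)c1 | intermediate
14 | 2-[[4-(benzyloxy)phenyl](hydroxy)methyl]-3-[2-[3-(benzyloxy)phenyl]ethyl]-5-methoxyphenol, racemic | COc1cc(O)c(C(O)c2ccc(OCc3ccccc3)cc2)c(CCc2cccc(OCc3ccccc3)c2)c1 | intermediate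
15 | 2-(4-hydroxybenzyl)-3-[2-(3-hydroxyphenyl)ethyl]-5-methoxyphenol (IN1159), achiral | COc1cc(O)c(Cc2ccc(O)cc2)c(CCc2cccc(O)c2)c1 | target

**Step count**

Total: 7 steps. Longest linear sequence: 6 steps (steps 1, 2, 3, 5, 6, 7); the diene is made in one step (step 4) and enters at step 5.

**Steps most likely to fail**

1. Step 5. The mixed ketal carbon of the cycloadduct may collapse by loss of silanol in competition with loss of methanol. The oxygen ortho to the ketone would then be delivered partly or largely as a methyl ether, and the differentiation of the two ring oxygens would be lost. The fallback sets out from ynone 7. The cycloaddition with 10 is run as before, and the aromatized crude product, then consisting mainly of [4-(benzyloxy)phenyl][2-[2-[3-(benzyloxy)phenyl]ethyl]-4,6-dimethoxyphenyl]methanone F1, is not separated. It is heated with magnesium iodide etherate in toluene, which should remove only the methyl group that can chelate to the ketone carbonyl; this reagent is preferred to boron trihalides because the two remote benzyl ethers must survive. This chelation-controlled dealkylation converges all material on phenol 13, where the route is rejoined.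

2. Step 6. Borohydride first deprotonates the chelated phenol, which turns the ketone into a vinylogous carboxylate; hydride delivery to this hindered, deactivated carbonyl may stall. The very electron-rich benzhydrol may also ionize and oligomerize on work-up. The fallback sets out from 13. Ethyl chloroformate and triethylamine in THF at 0 °C should give 2-[4-(benzyloxy)benzoyl]-3-[2-[3-(benzyloxy)phenyl]ethyl]-5-methoxyphenyl ethyl carbonate F2, in which the phenol is masked and the ketone activated. Sodium borohydride in aqueous THF, the established one-pot deoxygenation of O-acylated o-hydroxyaryl ketones to o-alkylphenols, should then give 2-[4-(benzyloxy)benzyl]-3-[2-[3-(benzyloxy)phenyl]ethyl]-5-methoxyphenol F3 directly. Hydrogenolysis of the two benzyl ethers of F3 (H2, Pd/C, EtOAc) rejoins the route at target 15.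

3. Step 3. Copper-mediated oxidative dimerization of the alkyne and hydrolysis or decarbonylation at the acyl palladium stage may outrun the coupling. The fallback sets out from alkyne 5. Deprotonation with n-BuLi in THF at −78 °C gives [4-[3-(benzyloxy)phenyl]but-1-yn-1-yl]lithium F4. Addition of F4 to commercial 4-(benzyloxy)benzaldehyde (O=Cc1ccc(OCc2ccccc2)cc1) should give racemic 1-[4-(benzyloxy)phenyl]-5-[3-(benzyloxy)phenyl]pent-2-yn-1-ol F5 after aqueous NH4Cl. Oxidation of this propargylic, benzylic alcohol with activated MnO2 in CH2Cl2 rejoins the route at ynone 7.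

**Further compounds**

F1 | step 5 | [4-(benzyloxy)phenyl][2-[2-[3-(benzyloxy)phenyl]ethyl]-4,6-dimethoxyphenyl]methanone | COc1cc(OC)c(C(=O)c2ccc(OCc3ccccc3)cc2)c(CCc2cccc(OCc3ccccc3)c2)c1
F2 | step 6 | 2-[4-(benzyloxy)benzoyl]-3-[2-[3-(benzyloxy)phenyl]ethyl]-5-methoxyphenyl ethyl carbonate | CCOC(=O)Oc1cc(OC)cc(CCc2cccc(OCc3ccccc3)c2)c1C(=O)c1ccc(OCc2ccccc2)cc1
F3 | step 6 | 2-[4-(benzyloxy)benzyl]-3-[2-[3-(benzyloxy)phenyl]ethyl]-5-methoxyphenol | COc1cc(O)c(Cc2ccc(OCc3ccccc3)cc2)c(CCc2cccc(OCc3ccccc3)c2)c1
F4 | step 3 | [4-[3-(benzyloxy)phenyl]but-1-yn-1-yl]lithium | [Li]C#CCCc1cccc(OCc2ccccc2)c1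
F5 | step 3 | 1-[4-(benzyloxy)phenyl]-5-[3-(benzyloxy)phenyl]pent-2-yn-1-ol (racemic) | OC(C#CCCc1cccc(OCc2ccccc2)c1)c1ccc(OCc2ccccc2)cc1
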